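The ratio I started from was one of two logarithms. In the east run a single-handed free catalyst joins coupling partner to a racemate, and at 20.0 min the logarithm of charge over what was left stood at 2.81 for the left-handed substrate and 0.155 for the right-handed one, a quotient of 18.1, which I named the selectivity factor s. I assumed that each substrate falls in proportion to its own amount against the same partner and catalyst, so that s holds however these two change; the north-east run gave 19.7, a difference that a scatter of 0.3 percentage points on so small a fall can hide.

| flask | left-handed substrate | right-handed substrate | coupling partner | free catalyst | remark | time |
|---|---|---|---|---|---|---|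
| north-east | 0.50 M | 0.50 M | 0.75 M | 0.41 mM | run made earlier |  |
| east | 0.50 M | 0.50 M | 0.75 M | 1.7 mM | run made earlier |  |
| elm | 0.50 M | 0.50 M | 0.750 M | 2.0 mM |  | 25 min |
| maple | 0.50 M | 0.50 M | 0.750 M | 0.60 mM |  | 25 min |

| run | time / min | right-handed substrate / % | left-handed substrate / % |
|---|---|---|---|
| north-east | 1.33 | 49.4 | 39.9 |
| north-east | 2.50 | 48.8 | 34.0 |
| north-east | 5.00 | 48.8 | 26.4 |
| north-east | 10.0 | 46.8 | 19.1 |
| north-east | 20.0 | 46.9 | 14.2 |
| east | 4.00 | 46.1 | 10.7 |
| east | 8.00 | 44.8 | 5.6 |
| east | 10.0 | 43.9 | 4.9 |
| east | 15.0 | 43.2 | 3.9 |
| east | 20.0 | 42.8 | 3.0 |

(standard deviation of a reading: 0.3 percentage points)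

- free catalyst is single-handed; left-handed substrate and right-handed substrate are mirror images of each other, charged as a racemate, each of them at the stated concentration
- the analysis behind the earlier runs scatters by 0.3 percentage points, standard deviation
- an excess is the difference of the two amounts in percent of their sum
- an excess is below zero if the other one leads

1. which one finishes higher in excess of right-handed substrate over left-handed substrate among what is left of the two ("neither" within 2 percentage points) (elm / maple / neither)
2. excess of right-handed substrate over left-handed substrate among what is left of the two at the end, elm
3. excess of right-handed substrate over left-handed substrate among what is left of the two at the end, maple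

The top rung of my ladder was the left-handed substrate, which in the north-east run began at an apparent constant of 0.170 min⁻¹. The next rung was the slowing, since over its last stretch that constant read 0.0296 min⁻¹. The balance of the coupling partner, the limiting reagent against both substrates together, gave 0.361 M at the last north-east reading if coupling were its one use, so a fall by a factor of 2.08 was less than the fall of the constant by a factor of 5.74, and I concluded that catalyst or partner was being lost some other way. The bottom rung was the right-handed substrate, s times slower by my assumption, and the last east reading showed 42.8% of it beside 3.0% of the left-handed substrate.

Thus I needed x, the left-handed logarithm at the last reading, which I let stand unchanged for the end at 25 min. Between the two runs x grew as catalyst to the power 0.565, which gave 3.08 for elm and 1.56 for maple. Dividing each by s for the right-handed substrate, I reckoned an excess of 89.7% for elm, higher than 62.8% for maple. The forecast, by its own account “an empirical interpolation, not a fitted mechanism”, said elm, with 91% for elm and 65% for maple, each above my own figure.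

Elm finished higher, at 89.9% against 66.2% for maple.

    coupling partner + free catalyst + right-handed substrate → free catalyst + right-handed product (k = 32.0 L² mol⁻² min⁻¹)
    2 free catalyst → spent catalyst (k = 15.0 L mol⁻¹ min⁻¹)
    coupling partner → decomposition product (k = 2.10 × 10⁻⁵ min⁻¹)
    coupling partner → decomposed reagent (k = 0.0470 min⁻¹)
    coupling partner + free catalyst + left-handed substrate → free catalyst + left-handed product (k = 600 L² mol⁻² min⁻¹)

In elm 0.162 M of coupling partner had become decomposed reagent by 25.0 min. Elm's 2.27% of left-handed substrate, put through s, gives 42.1% of right-handed substrate, and the flask held 42.4%. A neighbour, elm with 0.45 M of coupling partner, held 14.4% of left-handed substrate at the end, which s turns into an excess of 52.8%, and that flask stood at 53.0%.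

The runs are calculated on assumed constants.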